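(The readings are calculated from invented constants; noise was put on by code.)

4 questions stand on this flask, and we want to answer them with one division.

all flasks: Q 16 mM
- gamma: E 9.6 mM; L 0.32 mM; the very flask that is asked about, followed so far
- flask: E 9.60 mM; L 0.320 mM; time 4.0 h

- gamma (time / h: D / %, Q / %): 0.250: 7.9, 91.1; 0.500: 41.1, 60.7; 0.833: 57.1, 44.1; 1.50: 60.1, 40.2; 3.00: 59.5, 40.6

(readings scatter by 1 percentage point)

- east: change nothing and wait 4.0 h more
- south-east: at 4.0 h add E, 50.0% of the amount charged, then wait 4.0 h
- south-west: at 4.0 h take out 90% of the J then present, then wait 4.0 h
- north-east: at 4.0 h add L, 100% of the amount charged, then wait 4.0 h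
- west: at 4.0 h add Q, 50.0% of the amount charged, then wait 4.0 h

- additions bring no volume worth counting
- the earlier runs were read with a standard deviation of 1 percentage point

1. D, in percent of the Q first charged, at 4.0 h
2. the option that brings most further D ("none" if no option brings more than 2 percentage points) (east / south-east / south-west / north-east / west / none)
3. D present, in percent of the Q first charged, after south-east
4. D present, in percent of the Q first charged, after south-west

The gamma run is this flask followed so far. At 3.00 h its D and Q add up to 100% of the Q charged, so we read one D formed for each Q lost. D reads 60.1% at 1.50 h and 59.5% at 3.00 h, a flat line. The bench rule for a flat line in a one-to-one reaction is to look at the limiting reagent, and here that is E, because less E than Q was charged. So we divide the charged [E] by the charged [Q], which gives 60.0% in this flask, and we call this the E ceiling: the D, in percent of the Q first charged, that the E can pay for at one E per Q. The last reading stands 0.5 points from it, with a scatter of 1 point. The reading and the division come from different things, so this is a real check.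

The rule has two borders. It says where a flask stops but not when, and it takes E as the limiting reagent, which asks for [E]/[Q] below one. South-east lifts the ceiling to 90.0%, which leaves [E]/[Q] still below one, so E stays limiting. The wait of 4.0 h is 2.67 times the 1.50 h by which the gamma run had gone flat. The other options add no E, so on this reckoning they stay at the ceiling of 60.0%. We therefore commit to 60.0% now, 90.0% after south-east and 60.0% after south-west.

The forecast gives 60% now, names south-east as best, and gives 89% after south-east, a little below our figure, and 60.5% after south-west. Its ground is that “The plateau of about 60 % matches the charge ratio”.

The flask gives 60.0% at 4.0 h. The best option is south-east, bringing 30 points of further D, and D then stands at 90.0%; after south-west it stands at 60.0%.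

    Q + E + J → D + 2 J (k = 25.0 M⁻² s⁻¹)
    L + J ⇌ G, settled at all times (K = 7.80 × 10⁶ M⁻¹)
    Q + E → D + J (k = 0.00530 M⁻¹ s⁻¹)

The ceiling holds none of these constants, and the tying up of L + J as G moves D at 4.0 h by nothing. The ceiling after south-east, 90.0%, stands beside the 90.0% found. Now take the neighbour with 9.6 mM of Q, which sits on the border at 1.00 equiv of E: its ceiling is 100%. The computed flask gives 96.0% at 4.0 h, below that ceiling, with 4.0% of its Q and 4.0% of its E still there.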